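The ten-membered carbocycle (C1–C10) is opened at the C1=C10 double bond of the enal. C9, which carries the methoxy group, is bonded to C10, the α-carbon of the C14 carbonyl. C9 can therefore serve as the conjugate-addition site and C10 as the olefinating carbon of one C9=C10 alkylidene phosphonoacetate. In one operation methoxide adds at C9 and the C10 phosphonate carbanion condenses with a C1 aldehyde, creating the C9–O bond, the C9 stereocentre, the C1=C10 alkene and the ring. The precursor is an acyclic C1 aldehyde joined through the C4=C5 alkene (O15 as PMB ether) to the γ-lactone ring (O–C6–C7–C11–C12), with C8–OTBS and the alkylidene phosphonoacetate.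

Key step: step 15

Remark: C1–C15 in the text are germacrane locants (ring C1–C10, lactone carbons C11–C13, formyl carbon C14, hydroxymethyl carbon C15); where the CIP letter at C7 or C9 changes between neighbouring compounds, only the priorities change, not the geometry.
Remark: the condensation product 23 is assumed to form as a mixture of C9=C10 isomers (E drawn, C8 trans to phosphorus) and is carried on unseparated, because both isomers give the same methoxide adducts.

Step 1
Reactants: 1 2-butyne-1,4-diol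
Product: 2 4-[(4-methoxybenzyl)oxy]but-2-yn-1-ol
Conditions: 1 (3 equiv), NaH (1 equiv), THF/DMF, 0 °C; PMBCl (1 equiv), Bu4NI (cat.), 0 °C to rt
Reagents that add atoms: 4-methoxybenzyl chloride, COc1ccc(CCl)cc1
Why: Williamson etherification of the mono-alkoxide of the symmetrical diol, which is used in excess and removed by aqueous washing, should stop at the mono-PMB ether.

Step 2
Reactants: 2 4-[(4-methoxybenzyl)oxy]but-2-yn-1-ol
Product: 4 (Z)-3-iodo-4-[(4-methoxybenzyl)oxy]but-2-en-1-ol, via cyclic alkenylaluminate 3 (not isolated)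
Conditions: Red-Al (1.5 equiv), THF, 0 °C to rt; EtOAc; I2 (1.6 equiv), THF, −78 to 0 °C
Reagents that add atoms: iodine, II
Why: Hydroxyl-directed trans-hydroalumination of the propargylic alcohol places aluminium on the distal alkyne carbon (future C4) inside a five-membered alkoxyaluminate and iodinolysis with retention should give the Z vinyl iodide, which fixes C6 cis to the future C3 chain across C4=C5.

Step 3
Reactants: 4 (Z)-3-iodo-4-[(4-methoxybenzyl)oxy]but-2-en-1-ol, 5 2-vinyl-1,3-dioxolane
Product: 7 (E)-5-(1,3-dioxolan-2-yl)-3-{[(4-methoxybenzyl)oxy]methyl}pent-2-en-1-ol, via B-alkyl-9-BBN 6 (not isolated)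
Conditions: 5, 9-BBN-H, THF, 0 °C to rt; then 4, Pd(dppf)Cl2 (5 mol%), AsPh3, Cs2CO3, DMF/H2O, rt
Reagents that add atoms: none
Why: Anti-Markovnikov hydroboration of the terminal alkene followed by B-alkyl Suzuki–Miyaura coupling, which retains the vinyl iodide geometry and tolerates the free allylic alcohol, should attach C1–C3 at C4.

Step 4
Reactants: 7 (E)-5-(1,3-dioxolan-2-yl)-3-{[(4-methoxybenzyl)oxy]methyl}pent-2-en-1-ol
Product: 8 (E)-5-(1,3-dioxolan-2-yl)-3-{[(4-methoxybenzyl)oxy]methyl}pent-2-enal
Conditions: MnO2 (20 equiv), CH2Cl2, rt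
Reagents that add atoms: none
Why: Allylic oxidation with activated manganese dioxide is selective for the primary allylic alcohol and neutral, so the trisubstituted alkene geometry, the acetal and the PMB ether should be preserved.

Step 5
Reactants: 9 4-tert-butoxy-4-oxobutanoic acid, 10 (S)-4-benzyl-1,3-oxazolidin-2-one
Product: 12 tert-butyl 4-[(4S)-4-benzyl-2-oxo-1,3-oxazolidin-3-yl]-4-oxobutanoate, via mixed pivalic anhydride 11 (not isolated)
Conditions: PivCl, Et3N, THF, −20 °C; then 10, LiCl, −20 °C to rt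
Reagents that add atoms: none
Why: N-Acylation of the oxazolidinone through the mixed pivalic anhydride with LiCl/Et3N activation is a standard imide synthesis in which the hindered pivaloyl carbonyl is not attacked.

Step 6
Reactants: 12 tert-butyl 4-[(4S)-4-benzyl-2-oxo-1,3-oxazolidin-3-yl]-4-oxobutanoate, 8 (E)-5-(1,3-dioxolan-2-yl)-3-{[(4-methoxybenzyl)oxy]methyl}pent-2-enal
Product: 13 syn-aldol imide (6R,7S; C6–OH free; C12 tert-butyl ester)
Conditions: 12, Bu2BOTf (1.15 equiv), Et3N (1.3 equiv), CH2Cl2, −78 to 0 °C; 8, −78 to 0 °C; pH 7 buffer, MeOH, 30% H2O2, 0 °C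
Reagents that add atoms: none
Why: Evans syn-aldol reaction, in which the Z-dibutylboron enolate reacts through a closed chair transition state on the face away from the benzyl group, should set C7 (S) and C6 (R) in a syn relationship while the hindered tert-butyl ester neither enolises nor lactonises.

Step 7
Reactants: 13 syn-aldol imide
Product: 14 β-hydroxy Weinreb amide (6R,7S)
Conditions: MeNH(OMe)·HCl (3 equiv), AlMe3 (3 equiv), CH2Cl2, 0 °C; then 13, −20 to 0 °C; aq. Rochelle salt
Reagents that add atoms: N,O-dimethylhydroxylamine hydrochloride, CNOC.Cl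
Why: Aluminium-amide transamidation (Weinreb amide formation) of a β-hydroxy N-acyloxazolidinone is directed to the exocyclic carbonyl by the aluminium alkoxide of the free C6 hydroxyl and should leave the tert-butyl ester and both stereocentres untouched.

Step 8
Reactants: 14 β-hydroxy Weinreb amide, 15 1,3-dithiane
Product: 17 β-hydroxy 2-acyl-1,3-dithiane (6R,7S; C8 ketone; C9 as dithiane), via 2-lithio-1,3-dithiane 16 (not isolated)
Conditions: 15 (3.2 equiv), n-BuLi (3.0 equiv), THF, −30 °C; 14, −78 °C; AcOH, −78 °C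
Reagents that add atoms: none
Why: Acylation of 2-lithio-1,3-dithiane by the Weinreb amide stops at the ketone because the chelated tetrahedral adduct persists until the cold acidic quench, so C9 is introduced as a masked formyl group without epimerising C7.

Step 9
Reactants: 17 β-hydroxy 2-acyl-1,3-dithiane
Product: 18 C6-acetoxy C8-hydroxy dithiane (6R,7R,8S)
Conditions: MeCHO (8 equiv), SmI2 (0.3 equiv; pre-stirred with MeCHO until the blue colour has faded), THF, −10 °C
Reagents that add atoms: acetaldehyde, CC=O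
Why: Evans–Tishchenko reduction, in which the samarium-bound hemiacetal formed from the C6 hydroxyl and acetaldehyde delivers hydride intramolecularly to the C8 ketone through a six-membered transition state, should give the 1,3-anti (8S) alcohol with O6 acetylated and O8 free.

Step 10
Reactants: 18 C6-acetoxy C8-hydroxy dithiane
Product: 19 C6-acetoxy C8-silyloxy dithiane (6R,7S,8S)
Conditions: TBSOTf (1.3 equiv), 2,6-lutidine (2.5 equiv), CH2Cl2, −78 °C
Reagents that add atoms: tert-butyldimethylsilyl trifluoromethanesulfonate, CC(C)(C)[Si](C)(C)OS(=O)(=O)C(F)(F)F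
Why: Silylation of the hindered secondary C8 alcohol with the silyl triflate and 2,6-lutidine is fast at −78 °C, a temperature at which the acetal, the dithiane and the tert-butyl ester are not activated.

Step 11
Reactants: 19 C6-acetoxy C8-silyloxy dithiane
Product: 20 trans-γ-lactone dithiane (6R,7S,8S)
Conditions: K2CO3 (1.5 equiv), MeOH, 0 °C to rt
Reagents that add atoms: none
Why: Transesterification with methanol removes the C6 acetate and the liberated C6 alkoxide should close the γ-lactone by 5-exo-trig acyl substitution at the tert-butyl ester, the 6,7-syn relationship translating into the trans-4,5-disubstituted ring without a new stereocentre.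

Step 12
Reactants: 20 trans-γ-lactone dithiane
Product: 21 C8-silyloxy C9 aldehyde (6R,7S,8S)
Conditions: MeI (10 equiv), CaCO3 (5 equiv), MeCN/H2O (9:1), 45 °C
Reagents that add atoms: water, O
Why: S-Methylation turns the dithiane into a sulfonium leaving group and carbonate-buffered hydrolysis should release the C9 aldehyde without epimerising the α-silyloxy centre C8 or touching the dioxolane, the PMB ether and the alkene.

Step 13
Reactants: 21 C8-silyloxy C9 aldehyde, 22 methyl 2-(diethoxyphosphoryl)acetate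
Product: 23 C9=C10 alkylidene phosphonoacetate with C1 dioxolane (6R,7S,8S)
Conditions: TiCl4 (2 equiv), THF, 0 °C; 21, 22 (1.2 equiv); N-methylmorpholine (4 equiv), 0 °C to rt
Reagents that add atoms: none
Why: Titanium-mediated Knoevenagel condensation (Lehnert conditions) dehydrates the titanium aldolate instead of expelling phosphate, so the phosphonate is kept in the C9=C10 alkylidene product, and the THF-complexed Lewis acid with an amine base is mild enough for α-oxygenated aldehydes and cyclic acetals.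

Step 14
Reactants: 23 C9=C10 alkylidene phosphonoacetate with C1 dioxolane
Product: 24 seco C1 aldehyde with C9=C10 alkylidene phosphonoacetate (O8 TBS; O15 PMB; saturated 6,12-lactone; 6R,7S,8S)
Conditions: PPTS (0.3 equiv), acetone/H2O (10:1), 55 °C
Reagents that add atoms: water, O
Why: Acid-catalysed acetal hydrolysis with a pyridinium salt in wet acetone should unmask the C1 aldehyde, whereas the hindered secondary TBS ether, the PMB ether and the electron-poor alkylidene phosphonoacetate are inert to this weak acid.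

Step 15
Reactants: 24 seco C1 aldehyde with C9=C10 alkylidene phosphonoacetate, 25 sodium methoxide
Product: 27 macrocyclic 9-methoxy C14 methyl ester (O8 TBS; O15 PMB; saturated 6,12-lactone; 1(10)E,4E,6R,7S,8S,9S), via C9-methoxy phosphonate carbanion 26 (not isolated)
Conditions: 25 (1.05 equiv, 0.5 M in MeOH), THF, 0.002 M in 24, −40 to 0 °C; AcOH
Reagents that add atoms: none
Why: Proposed new method: oxa-Michael addition of methoxide to C9 of the alkylidene phosphonoacetate is an equilibrium that generates the sodium phosphonoacetate carbanion 26 at C10; 26 attacks the C1 formyl carbon and the derived oxaphosphetane collapses with loss of sodium diethyl phosphate, the only irreversible event, to leave the C1=C10 enoate. The closest known reactions are the intermolecular tandem conjugate addition/Horner–Wadsworth–Emmons olefination of vinyl- and alkylidenephosphonates and the intramolecular Horner–Wadsworth–Emmons macrocyclisation, whose combination on a medium ring has no direct precedent. The ten-membered carbocycle is closed by ring-closing olefination (formally 10-exo-trig attack of C10 on the C1 carbonyl) at high dilution, helped by two rigid elements of the chain, the C4=C5 alkene that holds C3 and C6 cis and the trans-disubstituted lactone. C9 is set under Curtin–Hammett control by the adjacent C8 silyloxy centre: the C9=C10 isomers of 24 and the C9 epimers of 26 equilibrate by retro-addition, and the epimer that can cyclise with C9–OMe anti to C8–OTBS (trans on the nascent ring, 9S) is expected to be consumed fastest. The step also needs C2 trans to the ester across C1=C10, which is both the usual outcome of stabilised phosphonoacetate olefination and the ring-cis geometry a ten-membered ring favours, and it needs the lactone to survive, which one equivalent of methoxide (stored as the weakly basic carbanion) at low temperature should ensure.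

Step 16
Reactants: 27 macrocyclic 9-methoxy C14 methyl ester
Product: 28 macrocyclic lactol C14 allylic alcohol (C12 anomers)
Conditions: DIBAL-H (5 equiv), CH2Cl2, −78 °C; aq. Rochelle salt
Reagents that add atoms: none
Why: DIBAL-H reduction takes the conjugated methyl ester to the allylic alcohol by 1,2-addition and halts the lactone at the lactol aluminate at −78 °C, so both carbonyl groups are adjusted together while silyl, PMB and methyl ethers are untouched.

Step 17
Reactants: 28 macrocyclic lactol C14 allylic alcohol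
Product: 29 macrocyclic C14 enal 6,12-lactone
Conditions: TEMPO (0.3 equiv), PhI(OAc)2 (3.5 equiv), CH2Cl2, rt
Reagents that add atoms: none
Why: Oxoammonium (TEMPO/PhI(OAc)2) oxidation converts the primary allylic alcohol into the enal and the lactol into the lactone under nearly neutral conditions, which should restore the 6,12-lactone without isomerising C1=C10.

Step 18
Reactants: 29 macrocyclic C14 enal 6,12-lactone
Product: 30 C14 ethylene acetal lactone
Conditions: TMSOCH2CH2OTMS (3 equiv), TMSOTf (0.1 equiv), CH2Cl2, −78 to −30 °C; pyridine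
Reagents that add atoms: 1,2-bis(trimethylsilyloxy)ethane, C[Si](C)(C)OCCO[Si](C)(C)C
Why: Noyori acetalisation with the bis-silyl ether of ethylene glycol and catalytic silyl triflate protects enals at low temperature without double-bond migration or conjugate addition and spares the lactone, the TBS ether and the PMB ether.

Step 19
Reactants: 30 C14 ethylene acetal lactone
Product: 33 α-methylene lactone C14 acetal, via Mannich base 31 (not isolated), via ammonium iodide 32 (not isolated)
Conditions: LDA (1.3 equiv), THF, −78 °C; CH2=NMe2+ I− (3 equiv), −78 °C to rt; MeI, MeOH, rt; aq. NaHCO3/EtOAc, rt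
Reagents that add atoms: N,N-dimethylmethyleneiminium iodide (Eschenmoser's salt), C=[N+](C)C.[I-]
Why: α-Methylenation by aminomethylation of the lactone lithium enolate with Eschenmoser's salt, N-quaternisation and base-induced β-elimination of trimethylamine is the standard route to α-methylene-γ-lactones, and with C14 masked as the acetal the lactone C11–H is the only acidic position.

Step 20
Reactants: 33 α-methylene lactone C14 acetal
Product: 34 C8 alcohol C14 enal (6R,7R,8S,9S)
Conditions: 48% aq. HF/MeCN (1:9), 0 °C to rt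
Reagents that add atoms: water, O
Why: Acidic fluoride desilylation with aqueous HF in acetonitrile cleaves the secondary TBS ether and, being an aqueous acid, should hydrolyse the enal acetal in the same flask, whereas the PMB ether, the methyl ether and the α-methylene lactone are stable to it.

Step 21
Reactants: 34 C8 alcohol C14 enal
Product: 35 C8 methacrylate O15-PMB ether
Conditions: methacrylic anhydride (3 equiv), Et3N (4 equiv), DMAP (0.2 equiv), CH2Cl2, 0 °C to rt
Reagents that add atoms: methacrylic anhydride, C=C(C)C(=O)OC(=O)C(C)=C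
Why: DMAP-catalysed acylation of the only free hydroxyl with the anhydride should give the C8 methacrylate with retention at C8 under conditions too mild for lactone migration or vinylogous loss of the C9 methoxy group.

Step 22
Reactants: 35 C8 methacrylate O15-PMB ether
Product: 36 CNP0114830.1 (target)
Conditions: DDQ (1.5 equiv), CH2Cl2/pH 7 buffer (10:1), 0 °C
Reagents that add atoms: none
Why: Oxidative PMB ether cleavage with DDQ in buffered wet dichloromethane proceeds through the benzylic oxocarbenium ion and is orthogonal to the enal, the α-methylene lactone and the methacrylate, so the C15 alcohol is released last.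

Compound list

1 | 2-butyne-1,4-diol | OCC#CCO | starting material
2 | 4-[(4-methoxybenzyl)oxy]but-2-yn-1-ol | OCC#CCOCc1ccc(OC)cc1 | intermediate
3 | sodium 2,2-bis(2-methoxyethoxy)-3-{[(4-methoxybenzyl)oxy]methyl}-2,5-dihydro-1,2-oxaluminol-2-uide (cyclic alkenylaluminate, not isolated) | [Na+].COCCO[Al-]1(OCCOC)OCC=C1COCc1ccc(OC)cc1 | intermediate
4 | (Z)-3-iodo-4-[(4-methoxybenzyl)oxy]but-2-en-1-ol | OC/C=C(\I)COCc1ccc(OC)cc1 | intermediate
5 | 2-vinyl-1,3-dioxolane | C=CC1OCCO1 | starting material
6 | 9-[2-(1,3-dioxolan-2-yl)ethyl]-9-borabicyclo[3.3.1]nonane (not isolated) | O1CCOC1CCB1C2CCCC1CCC2 | intermediate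
7 | (E)-5-(1,3-dioxolan-2-yl)-3-{[(4-methoxybenzyl)oxy]methyl}pent-2-en-1-ol | OC/C=C(/COCc1ccc(OC)cc1)CCC1OCCO1 | intermediate
8 | (E)-5-(1,3-dioxolan-2-yl)-3-{[(4-methoxybenzyl)oxy]methyl}pent-2-enal | O=C/C=C(/COCc1ccc(OC)cc1)CCC1OCCO1 | intermediate
9 | 4-tert-butoxy-4-oxobutanoic acid (mono-tert-butyl succinate) | CC(C)(C)OC(=O)CCC(=O)O | starting material
10 | (S)-4-benzyl-1,3-oxazolidin-2-one | O=C1N[C@@H](Cc2ccccc2)CO1 | starting material
11 | 4-tert-butoxy-4-oxobutanoic pivalic anhydride (not isolated) | CC(C)(C)OC(=O)CCC(=O)OC(=O)C(C)(C)C | intermediate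
12 | tert-butyl 4-[(4S)-4-benzyl-2-oxo-1,3-oxazolidin-3-yl]-4-oxobutanoate | CC(C)(C)OC(=O)CCC(=O)N1[C@@H](Cc2ccccc2)COC1=O | intermediate
13 | tert-butyl (3S,4R,5E)-3-{[(4S)-4-benzyl-2-oxo-1,3-oxazolidin-3-yl]carbonyl}-8-(1,3-dioxolan-2-yl)-4-hydroxy-6-{[(4-methoxybenzyl)oxy]methyl}oct-5-enoate (syn-aldol imide; germacrane 6R,7S) | C1COC(O1)CC/C(COCc1ccc(OC)cc1)=C\[C@@H](O)[C@H](CC(=O)OC(C)(C)C)C(=O)N1[C@@H](Cc2ccccc2)COC1=O | intermediate
14 | tert-butyl (3S,4R,5E)-8-(1,3-dioxolan-2-yl)-4-hydroxy-3-[methoxy(methyl)carbamoyl]-6-{[(4-methoxybenzyl)oxy]methyl}oct-5-enoate | C1COC(O1)CC/C(COCc1ccc(OC)cc1)=C\[C@@H](O)[C@H](CC(=O)OC(C)(C)C)C(=O)N(C)OC | intermediate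
15 | 1,3-dithiane | C1CSCSC1 | starting material
16 | 2-lithio-1,3-dithiane (not isolated) | [Li]C1SCCCS1 | intermediate
17 | tert-butyl (3S,4R,5E)-8-(1,3-dioxolan-2-yl)-3-(1,3-dithiane-2-carbonyl)-4-hydroxy-6-{[(4-methoxybenzyl)oxy]methyl}oct-5-enoate | C1COC(O1)CC/C(COCc1ccc(OC)cc1)=C\[C@@H](O)[C@H](CC(=O)OC(C)(C)C)C(=O)C1SCCCS1 | intermediate
18 | tert-butyl (3R,4R,5E)-4-acetoxy-8-(1,3-dioxolan-2-yl)-3-[(S)-(1,3-dithian-2-yl)(hydroxy)methyl]-6-{[(4-methoxybenzyl)oxy]methyl}oct-5-enoate (germacrane 6R,7R,8S) | C1COC(O1)CC/C(COCc1ccc(OC)cc1)=C\[C@@H](OC(C)=O)[C@H](CC(=O)OC(C)(C)C)[C@H](O)C1SCCCS1 | intermediate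
19 | tert-butyl (3S,4R,5E)-4-acetoxy-3-[(S)-(tert-butyldimethylsilyloxy)(1,3-dithian-2-yl)methyl]-8-(1,3-dioxolan-2-yl)-6-{[(4-methoxybenzyl)oxy]methyl}oct-5-enoate | C1COC(O1)CC/C(COCc1ccc(OC)cc1)=C\[C@@H](OC(C)=O)[C@H](CC(=O)OC(C)(C)C)[C@H](O[Si](C)(C)C(C)(C)C)C1SCCCS1 | intermediate
20 | (4S,5R)-4-[(S)-(tert-butyldimethylsilyloxy)(1,3-dithian-2-yl)methyl]-5-[(E)-4-(1,3-dioxolan-2-yl)-2-{[(4-methoxybenzyl)oxy]methyl}but-1-en-1-yl]dihydrofuran-2(3H)-one | C1COC(O1)CC/C(COCc1ccc(OC)cc1)=C\[C@H]1OC(=O)C[C@@H]1[C@H](O[Si](C)(C)C(C)(C)C)C1SCCCS1 | intermediate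
21 | (S)-2-(tert-butyldimethylsilyloxy)-2-{(2R,3S)-2-[(E)-4-(1,3-dioxolan-2-yl)-2-{[(4-methoxybenzyl)oxy]methyl}but-1-en-1-yl]-5-oxotetrahydrofuran-3-yl}acetaldehyde | C1COC(O1)CC/C(COCc1ccc(OC)cc1)=C\[C@H]1OC(=O)C[C@@H]1[C@H](O[Si](C)(C)C(C)(C)C)C=O | intermediate
22 | methyl 2-(diethoxyphosphoryl)acetate | COC(=O)CP(=O)(OCC)OCC | starting material
23 | methyl (2E,4S)-4-(tert-butyldimethylsilyloxy)-2-(diethoxyphosphoryl)-4-{(2R,3S)-2-[(E)-4-(1,3-dioxolan-2-yl)-2-{[(4-methoxybenzyl)oxy]methyl}but-1-en-1-yl]-5-oxotetrahydrofuran-3-yl}but-2-enoate | C1COC(O1)CC/C(COCc1ccc(OC)cc1)=C\[C@H]1OC(=O)C[C@@H]1[C@H](O[Si](C)(C)C(C)(C)C)/C=C(/P(=O)(OCC)OCC)C(=O)OC | intermediate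
24 | methyl (2E,4S)-4-(tert-butyldimethylsilyloxy)-2-(diethoxyphosphoryl)-4-{(2R,3S)-2-[(E)-2-{[(4-methoxybenzyl)oxy]methyl}-5-oxopent-1-en-1-yl]-5-oxotetrahydrofuran-3-yl}but-2-enoate (seco C1 aldehyde, key-step precursor) | O=CCC/C(COCc1ccc(OC)cc1)=C\[C@H]1OC(=O)C[C@@H]1[C@H](O[Si](C)(C)C(C)(C)C)/C=C(/P(=O)(OCC)OCC)C(=O)OC | intermediate
25 | sodium methoxide | [Na+].[O-]C | starting material
26 | sodium salt of the C10 carbanion formed by methoxide addition at C9 of 24 (germacrane 6R,7S,8S,9R; not isolated) | [Na+].O=CCC/C(COCc1ccc(OC)cc1)=C\[C@H]1OC(=O)C[C@@H]1[C@H](O[Si](C)(C)C(C)(C)C)[C@@H](OC)[C-](C(=O)OC)P(=O)(OCC)OCC | intermediate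
27 | methyl (1(10)E,4E,6R,7S,8S,9S)-8-(tert-butyldimethylsilyloxy)-9-methoxy-15-[(4-methoxybenzyl)oxy]-13-norgermacra-1(10),4-dien-12,6-olid-14-oate | CC(C)(C)[Si](C)(C)O[C@H]1[C@H]2CC(=O)O[C@@H]2/C=C(/COCc3ccc(OC)cc3)CC/C=C(/C(=O)OC)[C@@H]1OC | intermediate
28 | (1(10)Z,4E,6R,7S,8S,9S)-8-(tert-butyldimethylsilyloxy)-9-methoxy-15-[(4-methoxybenzyl)oxy]-12,6-epoxy-13-norgermacra-1(10),4-diene-12,14-diol (lactol, C12 anomers) | CC(C)(C)[Si](C)(C)O[C@H]1[C@H]2CC(O)O[C@@H]2/C=C(/COCc3ccc(OC)cc3)CC/C=C(/CO)[C@@H]1OC | intermediate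
29 | (1(10)E,4E,6R,7S,8S,9S)-8-(tert-butyldimethylsilyloxy)-9-methoxy-15-[(4-methoxybenzyl)oxy]-14-oxo-13-norgermacra-1(10),4-dien-12,6-olide | CC(C)(C)[Si](C)(C)O[C@H]1[C@H]2CC(=O)O[C@@H]2/C=C(/COCc3ccc(OC)cc3)CC/C=C(/C=O)[C@@H]1OC | intermediate
30 | 14,14-ethylenedioxy acetal of 29 (C10 bears a 1,3-dioxolan-2-yl group) | CC(C)(C)[Si](C)(C)O[C@H]1[C@H]2CC(=O)O[C@@H]2/C=C(/COCc3ccc(OC)cc3)CC/C=C(/C3OCCO3)[C@@H]1OC | intermediate
31 | 11-(dimethylaminomethyl) derivative of 30 (Mannich base, C11 epimers; not isolated) | CC(C)(C)[Si](C)(C)O[C@H]1[C@H]2C(CN(C)C)C(=O)O[C@@H]2/C=C(/COCc3ccc(OC)cc3)CC/C=C(/C3OCCO3)[C@@H]1OC | intermediate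
32 | 11-(trimethylammoniomethyl) iodide of 30 (not isolated) | CC(C)(C)[Si](C)(C)O[C@H]1[C@H]2C(C[N+](C)(C)C)C(=O)O[C@@H]2/C=C(/COCc3ccc(OC)cc3)CC/C=C(/C3OCCO3)[C@@H]1OC.[I-] | intermediate
33 | (1(10)E,4E,6R,7S,8S,9S)-8-(tert-butyldimethylsilyloxy)-14,14-ethylenedioxy-9-methoxy-15-[(4-methoxybenzyl)oxy]germacra-1(10),4,11(13)-trien-12,6-olide | CC(C)(C)[Si](C)(C)O[C@H]1[C@H]2C(=C)C(=O)O[C@@H]2/C=C(/COCc3ccc(OC)cc3)CC/C=C(/C3OCCO3)[C@@H]1OC | intermediate
34 | (1(10)E,4E,6R,7R,8S,9S)-8-hydroxy-9-methoxy-15-[(4-methoxybenzyl)oxy]-14-oxogermacra-1(10),4,11(13)-trien-12,6-olide | O[C@H]1[C@H]2C(=C)C(=O)O[C@@H]2/C=C(/COCc3ccc(OC)cc3)CC/C=C(/C=O)[C@@H]1OC | intermediate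
35 | (1(10)E,4E,6R,7S,8S,9S)-9-methoxy-15-[(4-methoxybenzyl)oxy]-8-(methacryloyloxy)-14-oxogermacra-1(10),4,11(13)-trien-12,6-olide | C=C(C)C(=O)O[C@H]1[C@H]2C(=C)C(=O)O[C@@H]2/C=C(/COCc3ccc(OC)cc3)CC/C=C(/C=O)[C@@H]1OC | intermediate
36 | CNP0114830.1: (1(10)E,4E,6R,7S,8S,9S)-15-hydroxy-9-methoxy-8-(methacryloyloxy)-14-oxogermacra-1(10),4,11(13)-trien-12,6-olide | C=C(C)C(=O)O[C@H]1[C@H]2C(=C)C(=O)O[C@@H]2/C=C(/CO)CC/C=C(/C=O)[C@@H]1OC | target

Total step count: 22. Longest linear sequence: 21 steps (steps 1–4 and 6–22 from 2-butyne-1,4-diol; step 5 makes the imide in a side branch).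

Steps most likely to fail

Step 15 (proposed new method). The reversible methoxide addition may be outrun by intermolecular olefination, by γ-deprotonation at C8 with loss of that centre, or by methanolysis of the lactone; the cyclisation may also select the unwanted C9 epimer. The fallback separates the two events with known reactions and runs from 23 back to 27. Methanol is added across C9=C10 of acetal 23 with catalytic NaOMe in MeOH/THF at −20 °C (oxa-Michael addition to an alkylidene phosphonoacetate; no aldehyde is present and an acidic work-up recloses any opened lactone). This gives the C9-methoxy phosphonoacetate acetal F1, whose C9 epimers are separated by chromatography (C10 is irrelevant). PPTS in wet acetone then frees the C1 aldehyde to give the C9-methoxy phosphonoacetate aldehyde F2. Intramolecular Horner–Wadsworth–Emmons macrocyclisation under Masamune–Roush conditions (LiCl, DBU, MeCN, slow addition at high dilution), with no nucleophilic alkoxide present, closes the ring to 27.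

Step 13. The Lewis acid may strip the dioxolane or the PMB ether, or the titanium enolate of the aldehyde may epimerise C8. The fallback replaces condensation by olefination and runs from 21 back to 23. Tetraethyl methylenediphosphonate is C-acylated (NaH, ClCO2Me, THF) to methyl 2,2-bis(diethoxyphosphoryl)acetate F3. Its sodium salt is combined with 21 in THF at 0 °C to rt, and Horner–Wadsworth–Emmons loss of one phosphoryl group (the reaction type that turns geminal bisphosphonates and aldehydes into vinylphosphonates) should give 23 without a Lewis acid.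

Step 9. Residual samarium(II) may transfer an electron to the C–S bonds, sulfur may inhibit the catalyst, or the acetyl group may migrate between O6 and O8 and erase the differentiation of the two oxygens. The fallback uses hydroxyl-directed borohydride reduction and runs from 17 back to 20. Me4NBH(OAc)3 in MeCN/AcOH at −30 °C (Evans–Saksena reduction, 1,3-anti) gives the anti diol F4. K2CO3 in MeOH under equilibrating conditions closes the thermodynamically preferred trans-4,5-disubstituted 6,12-lactone and leaves the C8 hydroxyl free, giving the hydroxy lactone F5. TBSOTf/2,6-lutidine then gives 20.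

Further compounds
F1 | step 15 | methyl (3R,4S)-4-(tert-butyldimethylsilyloxy)-2-(diethoxyphosphoryl)-4-{(2R,3S)-2-[(E)-4-(1,3-dioxolan-2-yl)-2-{[(4-methoxybenzyl)oxy]methyl}but-1-en-1-yl]-5-oxotetrahydrofuran-3-yl}-3-methoxybutanoate (C2 epimers) | C1COC(O1)CC/C(COCc1ccc(OC)cc1)=C\[C@H]1OC(=O)C[C@@H]1[C@H](O[Si](C)(C)C(C)(C)C)[C@@H](OC)C(C(=O)OC)P(=O)(OCC)OCC
F2 | step 15 | methyl (3R,4S)-4-(tert-butyldimethylsilyloxy)-2-(diethoxyphosphoryl)-3-methoxy-4-{(2R,3S)-2-[(E)-2-{[(4-methoxybenzyl)oxy]methyl}-5-oxopent-1-en-1-yl]-5-oxotetrahydrofuran-3-yl}butanoate (C2 epimers) | O=CCC/C(COCc1ccc(OC)cc1)=C\[C@H]1OC(=O)C[C@@H]1[C@H](O[Si](C)(C)C(C)(C)C)[C@@H](OC)C(C(=O)OC)P(=O)(OCC)OCC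
F3 | step 13 | methyl 2,2-bis(diethoxyphosphoryl)acetate | COC(=O)C(P(=O)(OCC)OCC)P(=O)(OCC)OCC
F4 | step 9 | tert-butyl (3S,4R,5E)-8-(1,3-dioxolan-2-yl)-3-[(S)-(1,3-dithian-2-yl)(hydroxy)methyl]-4-hydroxy-6-{[(4-methoxybenzyl)oxy]methyl}oct-5-enoate | C1COC(O1)CC/C(COCc1ccc(OC)cc1)=C\[C@@H](O)[C@H](CC(=O)OC(C)(C)C)[C@H](O)C1SCCCS1
F5 | step 9 | (4R,5R)-5-[(E)-4-(1,3-dioxolan-2-yl)-2-{[(4-methoxybenzyl)oxy]methyl}but-1-en-1-yl]-4-[(S)-(1,3-dithian-2-yl)(hydroxy)methyl]dihydrofuran-2(3H)-one | C1COC(O1)CC/C(COCc1ccc(OC)cc1)=C\[C@H]1OC(=O)C[C@@H]1[C@H](O)C1SCCCS1
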